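**Strategy.** Everything rests on a retro-transannular Diels–Alder cut through ring B. Breaking C9–C14 and C8–C17 unfolds the cis-decalin (ring A C9–C14, ring B C8/C9/C14–C17) and the 16-membered lactone into a single 24-membered macrolactone octaene. The step exploits the C15=C16 cyclohexene retron, the four-carbon C10–C13 tether with its syn C11/C13 oxygens, and the fact that C7 and C18 sit on one face. In one thermal operation it forms two C–C bonds, closes rings A and B, contracts the macrocycle, and sets C8 (quaternary), C9, C14 and C17. The precursor holds only chain stereocentres and is closed at C15–C16, so the diene first exists inside the ring.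

Key step: step 27

Remark (numbering and reading of the SMILES): C1 is the lactone carbonyl and C27 the terminal methyl. The SMILES is read as 2E,4Z,6E,18E,20E and 8R,9R,11S,13S,14R,17R,22R,23R,24R,25S,26R, with H-9, H-11, H-13, H-14, H-17 and CH3-8 all on one face of the decalin.

Assumption: compounds 1, 10, 15, 22 and 30 are taken as purchasable in the stated enantiomeric form.

Step 1
Reactants: 1 tert-butyl 2-[(4R,6S)-6-(hydroxymethyl)-2,2-dimethyl-1,3-dioxan-4-yl]acetate
Product: 2 tert-butyl 2-[(4R,6S)-6-formyl-2,2-dimethyl-1,3-dioxan-4-yl]acetate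
Conditions: TEMPO (cat.), PhI(OAc)2, CH2Cl2, rt
Reagents that add atoms: none
Why: TEMPO-catalysed oxoammonium oxidation takes the primary alcohol (C14) to the aldehyde under neutral conditions that spare the acetonide, the tert-butyl ester and the C13 stereocentre.

Step 2
Reactants: 2 tert-butyl 2-[(4R,6S)-6-formyl-2,2-dimethyl-1,3-dioxan-4-yl]acetate
Product: 3 tert-butyl 2-[(4R,6S)-6-ethynyl-2,2-dimethyl-1,3-dioxan-4-yl]acetate
Conditions: Ohira–Bestmann reagent, K2CO3, MeOH, 0 °C to rt
Reagents that add atoms: dimethyl (1-diazo-2-oxopropyl)phosphonate, COP(=O)(OC)C(=[N+]=[N-])C(C)=O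
Why: Ohira–Bestmann (Seyferth–Gilbert) homologation converts the aldehyde into the terminal alkyne C14≡C15 under mild carbonate conditions, and C13 is safe because its cis-diequatorial dioxane is also the thermodynamic epimer.

Step 3
Reactants: 3 tert-butyl 2-[(4R,6S)-6-ethynyl-2,2-dimethyl-1,3-dioxan-4-yl]acetate
Product: 4 (4R,6S)-6-ethynyl-4-hydroxyoxan-2-one
Conditions: TFA, CH2Cl2 (trace H2O), 0 °C to rt
Reagents that add atoms: none
Why: Acidolysis strips acetonide and tert-butyl ester and the 3,5-dihydroxy acid should lactonise only through O13 (six-membered ring rather than β-lactone), so the pyranone template tells the two syn hydroxyls apart and leaves O11–H free.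

Step 4
Reactants: 4 (4R,6S)-6-ethynyl-4-hydroxyoxan-2-one
Product: 5 (4R,6S)-6-ethynyl-4-methoxyoxan-2-one
Conditions: Me3OBF4, 1,8-bis(dimethylamino)naphthalene, 4 Å MS, CH2Cl2, rt
Reagents that add atoms: trimethyloxonium tetrafluoroborate, C[O+](C)C.F[B-](F)(F)F
Why: O-Alkylation with Meerwein salt in the presence of a non-nucleophilic proton scavenger methylates O11 without forming an alkoxide, which avoids E1cB elimination of the β-oxygenated lactone.

Step 5
Reactants: 5 (4R,6S)-6-ethynyl-4-methoxyoxan-2-one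
Product: 6 (4R,6S)-6-ethynyl-4-methoxyoxan-2-ol (lactol; both anomers)
Conditions: DIBAL-H, CH2Cl2, −78 °C; Rochelle salt work-up
Reagents that add atoms: none
Why: Partial reduction of the δ-lactone with DIBAL-H stops at the stable aluminium lactolate at low temperature and delivers the lactol as a masked C9 aldehyde.

Step 6
Reactants: 6 (4R,6S)-6-ethynyl-4-methoxyoxan-2-ol
Product: 7 (3S,5S,7Z)-8-iodo-5-methoxynon-7-en-1-yn-3-ol (C8–C15 unit)
Conditions: [Ph3PEt]I, n-BuLi, THF; I2, −78 °C; NaHMDS, −20 °C; then 6, −78 to −20 °C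
Reagents that add atoms: ethyltriphenylphosphonium iodide, CC[P+](c1ccccc1)(c1ccccc1)c1ccccc1.[I-]; iodine, II
Why: Stork–Zhao-type Wittig olefination of the ring-opened hydroxy aldehyde with the non-stabilised α-iodoethylidene ylide is under kinetic cis control and should place iodine cis to C10 (the Z geometry needed for the dienophile) while releasing O13–H.

Step 7
Reactants: 7 (3S,5S,7Z)-8-iodo-5-methoxynon-7-en-1-yn-3-ol
Product: 8 triethyl{[(3S,5S,7Z)-8-iodo-5-methoxynon-7-en-1-yn-3-yl]oxy}silane
Conditions: TESCl, imidazole, CH2Cl2, 0 °C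
Reagents that add atoms: chlorotriethylsilane, CC[Si](Cl)(CC)CC
Why: Standard silylation caps the only hydroxyl as a TES ether that can later be removed in the presence of a TBS ether.

Step 8
Reactants: 8 triethyl{[(3S,5S,7Z)-8-iodo-5-methoxynon-7-en-1-yn-3-yl]oxy}silane
Product: 9 2-[(1E,3S,5S,7Z)-8-iodo-5-methoxy-3-(triethylsilyloxy)nona-1,7-dien-1-yl]-4,4,5,5-tetramethyl-1,3,2-dioxaborolane
Conditions: HBpin, Cp2ZrHCl (cat.), Et3N (cat.), CH2Cl2, 40 °C
Reagents that add atoms: pinacolborane, CC1(C)OBOC1(C)C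
Why: Zirconocene-catalysed syn hydroboration of the terminal alkyne with pinacolborane places boron on C15 and should give the E-alkenylboronate, the hindered trisubstituted alkenyl iodide being inert to the hydride.

Step 9
Reactants: 10 but-2-yn-1-ol
Product: 12 (Z)-3-iodobut-2-en-1-ol, via cyclic vinylalanate 11 (not isolated)
Conditions: Red-Al, THF, 0 °C to rt; then I2, −78 to 0 °C
Reagents that add atoms: iodine, II
Why: Hydroxyl-directed trans-hydroalumination gives the five-membered vinylalanate with aluminium on the methyl-bearing carbon, and iodinolysis with retention fixes iodine cis to the carbinol carbon, which is the 4Z geometry of the target.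

Step 10
Reactants: 12 (Z)-3-iodobut-2-en-1-ol
Product: 14 ethyl (2E,4Z)-5-iodohexa-2,4-dienoate, via (Z)-3-iodobut-2-enal 13 (not isolated)
Conditions: MnO2, Ph3P=CHCO2Et, CH2Cl2, rt, dark
Reagents that add atoms: ethyl (triphenylphosphoranylidene)acetate, CCOC(=O)C=P(c1ccccc1)(c1ccccc1)c1ccccc1
Why: Tandem allylic MnO2 oxidation and Wittig olefination traps the isomerisation-prone Z-iodoenal in situ with a stabilised ylide, which should give the 2E alkene and keep the 4Z iodide.

Step 11
Reactants: 14 ethyl (2E,4Z)-5-iodohexa-2,4-dienoate; 15 (E)-1,2-bis(tributylstannyl)ethene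
Product: 16 ethyl (2E,4Z,6E)-5-methyl-7-(tributylstannyl)hepta-2,4,6-trienoate
Conditions: 15 (excess), PdCl2(MeCN)2 (cat.), DMF, rt, dark
Reagents that add atoms: none
Why: Stille coupling of the alkenyl iodide with an excess of the symmetrical distannane proceeds with retention at both partners and stops after one C–C bond, installing C6=C7 (E) with a tin handle on C7.

Step 12
Reactants: 16 ethyl (2E,4Z,6E)-5-methyl-7-(tributylstannyl)hepta-2,4,6-trienoate
Product: 17 (2E,4Z,6E)-5-methyl-7-(tributylstannyl)hepta-2,4,6-trienoic acid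
Conditions: LiOH, THF/MeOH/H2O, rt; then dilute HCl to pH 5, 0 °C
Reagents that add atoms: lithium hydroxide, [Li+].[OH-]
Why: Saponification of the ethyl ester leaves the alkenylstannane and the triene geometry intact provided that the acidification is stopped at weakly acidic pH.

Step 13
Reactants: 9 C8–C15 iodide/boronate; 17 C1–C7 stannyl trienoic acid
Product: 18 (2E,4Z,6E,8Z,11S,13S,14E)-11-methoxy-5,8-dimethyl-15-(4,4,5,5-tetramethyl-1,3,2-dioxaborolan-2-yl)-13-(triethylsilyloxy)pentadeca-2,4,6,8,14-pentaenoic acid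
Conditions: Pd2(dba)3·CHCl3 (cat.), AsPh3, i-Pr2NEt, DMF, rt, dark
Reagents that add atoms: none
Why: Stille coupling under neutral conditions free of oxygen base joins C7 to C8 with retention of the 6E and 8Z geometries, and the pinacolboronate stays silent because it cannot transmetalate without an oxygen base.

Step 14
Reactants: 10 but-2-yn-1-ol
Product: 20 (E)-3-iodobut-2-en-1-ol, via zirconated allyl alkoxide 19 (not isolated)
Conditions: Cp2ZrHCl (excess), THF, rt, dark; then I2, −78 to 0 °C
Reagents that add atoms: iodine, II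
Why: Hydrozirconation with excess Schwartz reagent is a syn addition that equilibrates zirconium to the less hindered methyl-bearing carbon, and iodinolysis with retention should give the E-iodide needed for C18=C19.

Step 15
Reactants: 20 (E)-3-iodobut-2-en-1-ol
Product: 21 (E)-3-iodobut-2-enal
Conditions: MnO2, CH2Cl2, rt, dark
Reagents that add atoms: none
Why: Chemoselective MnO2 oxidation of the allylic alcohol gives the enal (C17–C19) without E/Z isomerisation or loss of iodine.

Step 16
Reactants: 22 tert-butyl N-[(2R)-1-oxopropan-2-yl]carbamate (N-Boc-D-alaninal)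
Product: 24 tert-butyl N-[(2R,3S,4S)-3-hydroxy-4-methylhex-5-en-2-yl]carbamate, via borinate ester 23 (not isolated)
Conditions: trans-2-butene, n-BuLi, KOt-Bu, THF, −78 to −45 °C; (−)-Ipc2BOMe, −78 °C; BF3·OEt2; 22, −78 °C; then NaOH, H2O2, rt
Reagents that add atoms: trans-but-2-ene, C/C=C/C
Why: Brown E-crotylboration runs through a closed chair transition state, so the E-crotyl geometry sets C24/C25 anti and the (+)-α-pinene-derived ligands choose the aldehyde face that gives 25S, anti to the nitrogen on C26 that comes from D-alanine.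

Step 17
Reactants: 24 tert-butyl N-[(2R,3S,4S)-3-hydroxy-4-methylhex-5-en-2-yl]carbamate
Product: 26 N-[(2R,3S,4S)-3-hydroxy-4-methylhex-5-en-2-yl]acetamide, via ammonium chloride 25 (not isolated)
Conditions: HCl (dioxane), CH2Cl2, 0 °C to rt; concentrate; then Ac2O, Et3N, CH2Cl2, 0 °C
Reagents that add atoms: acetic anhydride, CC(=O)OC(C)=O
Why: Acidolysis of the Boc group followed by chemoselective N-acetylation of the far more nucleophilic amine installs the acetamide of the target early, so that no strong acid is needed once the polyenes are present.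

Step 18
Reactants: 26 N-[(2R,3S,4S)-3-hydroxy-4-methylhex-5-en-2-yl]acetamide
Product: 27 N-[(2R,3S,4S)-3-(tert-butyldimethylsilyloxy)-4-methylhex-5-en-2-yl]acetamide
Conditions: TBSOTf, 2,6-lutidine, CH2Cl2, 0 °C; aqueous work-up
Reagents that add atoms: tert-butyldimethylsilyl triflate, CC(C)(C)[Si](C)(C)OS(=O)(=O)C(F)(F)F
Why: Silylation with the triflate protects the hindered O25 as a robust TBS ether, any silyl imidate formed on the amide being hydrolysed on work-up.

Step 19
Reactants: 27 N-[(2R,3S,4S)-3-(tert-butyldimethylsilyloxy)-4-methylhex-5-en-2-yl]acetamide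
Product: 29 N-[(2R,3S,4R)-3-(tert-butyldimethylsilyloxy)-4-methyl-5-oxopentan-2-yl]acetamide, via secondary ozonide 28 (not isolated)
Conditions: O3, CH2Cl2, −78 °C; then PPh3, −78 °C to rt
Reagents that add atoms: ozone, [O-][O+]=O
Why: Ozonolysis with reductive work-up cleaves the terminal alkene to the C23 aldehyde under neutral conditions that do not epimerise C24.

Step 20
Reactants: 30 (S)-but-3-yn-2-ol
Product: 31 (S)-but-3-yn-2-yl methanesulfonate
Conditions: MsCl, Et3N, CH2Cl2, −78 to 0 °C
Reagents that add atoms: methanesulfonyl chloride, CS(=O)(=O)Cl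
Why: Mesylation at oxygen activates the propargylic alcohol without touching its stereocentre.

Step 21
Reactants: 29 C23 aldehyde; 31 (S)-but-3-yn-2-yl methanesulfonate
Product: 32 N-[(2R,3S,4S,5R,6R)-3-(tert-butyldimethylsilyloxy)-5-hydroxy-4,6-dimethyloct-7-yn-2-yl]acetamide
Conditions: Pd(OAc)2 (cat.), PPh3 (cat.), Et2Zn, THF, −78 to −20 °C; NH4Cl work-up
Reagents that add atoms: none
Why: Marshall propargylation (anti SN2′ oxidative addition, Pd-to-Zn exchange, cyclic SE2′ addition of the axially chiral allenylzinc) should set C22/C23 anti with C22 fixed by the mesylate through net inversion, and C23/C24 syn in the Felkin sense that the anti α-methyl β-silyloxy aldehyde itself prefers.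

Step 22
Reactants: 32 homopropargylic alcohol
Product: 33 N-[(2R,3S,4S,5R,6R,7E)-3-(tert-butyldimethylsilyloxy)-5-hydroxy-4,6-dimethyl-8-(tributylstannyl)oct-7-en-2-yl]acetamide
Conditions: Bu3SnH, PdCl2(PPh3)2 (cat.), THF, 0 °C
Reagents that add atoms: tributyltin hydride, CCCC[SnH](CCCC)CCCC
Why: Palladium-catalysed syn hydrostannation places tin on the unhindered alkyne terminus because C22 is branched, giving the E-alkenylstannane in the presence of the free OH and NH groups.

Step 23
Reactants: 33 C20 alkenylstannane; 21 (E)-3-iodobut-2-enal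
Product: 34 N-[(2R,3S,4S,5R,6R,7E,9E)-3-(tert-butyldimethylsilyloxy)-5-hydroxy-4,6,9-trimethyl-11-oxoundeca-7,9-dien-2-yl]acetamide
Conditions: PdCl2(MeCN)2 (cat.), DMF, rt, dark
Reagents that add atoms: none
Why: Stille coupling of an unhindered terminal alkenylstannane with an electron-poor alkenyl iodide forms C19–C20 under neutral conditions with retention of both E geometries.

Step 24
Reactants: 34 C17 dienal
Product: 35 N-[(2R,3S,4S,5R,6R,7E,9E,11E)-3-(tert-butyldimethylsilyloxy)-5-hydroxy-12-iodo-4,6,9-trimethyldodeca-7,9,11-trien-2-yl]acetamide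
Conditions: CrCl2, CHI3, THF/dioxane, 0 °C, dark
Reagents that add atoms: iodoform, IC(I)I
Why: Takai olefination with the gem-dichromium species from iodoform is E-selective, tolerates free hydroxyl and amide groups and adds C16 as the alkenyl iodide.

Step 25
Reactants: 18 C1–C15 acid; 35 C16–C27 alcohol
Product: 37 open-chain ester of 18 on O23 of 35 (C15 boronate; C16 iodide; C13-OTES; C25-OTBS), via mixed anhydride 36 (not isolated)
Conditions: 2,4,6-trichlorobenzoyl chloride, Et3N, toluene, rt; then 35, DMAP, rt, dark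
Reagents that add atoms: none
Why: Yamaguchi esterification through the mixed anhydride and the acylpyridinium ion acylates the hindered O23, the only free hydroxyl, with retention at C23 and without affecting boronate, iodide or silyl ethers.

Step 26
Reactants: 37 open-chain ester
Product: 38 24-membered macrolactone (2E,4Z,6E,8Z,14E,16E,18E,20E)-octaene (C13-OTES; C25-OTBS)
Conditions: Pd(PPh3)4 (cat.), TlOEt, THF/H2O, high dilution, rt, degassed, dark
Reagents that add atoms: none
Why: Intramolecular Suzuki–Miyaura coupling under thallium(I)-accelerated aqueous conditions at high dilution joins C15 to C16 with retention at both alkenes, closing the 24-membered ring at room temperature and creating the 14E,16E-diene only at this point.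

Step 27
Reactants: 38 24-membered macrolactone octaene
Product: 39 13-O-TES-25-O-TBS-13-O-descarbamoyl superstolide A (cis-decalin fused to the 16-membered lactone; all stereocentres as in 43)
Conditions: toluene, BHT, high dilution, degassed, 80 °C, dark
Reagents that add atoms: none
Why: The step is a concerted suprafacial [4π+2π] cycloaddition across the ring between the 14E,16E-diene and the 8Z-alkene that ends the tetraenoate (LUMO lowered vinylogously by the ester), the closest known reaction type being the transannular Diels–Alder reaction of macrocyclic trienes. Bond C9–C14 closes ring A as a six-membered carbocycle over the four-carbon C10–C13 tether, bond C8–C17 closes ring B as the cyclohexene that keeps C15=C16, and the rest of the perimeter (C1–C8, C17–C23, O) becomes the 16-membered lactone. C8 and C9 copy the Z geometry of the dienophile (CH3-8 cis to H-9), C14 and C17 copy the E,E geometry of the diene (H-14 cis to H-17), and the endo mode, with C7 and C10 under the diene, ties the two pairs together to give the cis ring fusion with C7 and C18 on one face. The endo mode is enforced by the ring, because the trienoate arm on C8 and the dienyl arm on C17 are joined through C1–O–C23 and can be spanned only when they stack, whereas the exo mode would point them apart. The absolute face follows from C11 and C13, since the tether folds as a chair with OMe, OTES and the fully substituted C8 equatorial and the slim C15 axial, while attack on the other face would force C8 or both oxygens into axial positions. The step also needs site selectivity over other diene/ene pairings and over 6π closure of the 2E,4Z,6E-triene, and this rests on the short tether, which holds only C9 and C14 within bonding distance at a temperature below that of the competing channels.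

Step 28
Reactants: 39 13-O-TES-25-O-TBS tricycle
Product: 40 25-O-TBS-13-O-descarbamoyl superstolide A (free C13-OH)
Conditions: PPTS (cat.), MeOH/CH2Cl2, 0 °C
Reagents that add atoms: none
Why: Mild acid-catalysed methanolysis removes the less hindered and more labile TES ether while the TBS ether on the congested C25 stays in place.

Step 29
Reactants: 40 C13 alcohol
Product: 42 25-O-TBS superstolide A, via N-trichloroacetyl carbamate 41 (not isolated)
Conditions: Cl3CC(O)NCO, CH2Cl2, −78 to 0 °C; then K2CO3 (cat.), MeOH, 0 °C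
Reagents that add atoms: trichloroacetyl isocyanate, O=C=NC(=O)C(Cl)(Cl)Cl
Why: Addition of the C13 alcohol to the highly electrophilic acyl isocyanate and brief methanolysis of the trichloroacetyl group give the primary carbamate with retention at C13 and faster than the lactone can transesterify.

Step 30
Reactants: 42 25-O-TBS superstolide A
Product: 43 superstolide A
Conditions: HF·pyridine, pyridine, THF, 0 °C to rt
Reagents that add atoms: none
Why: Fluoride-mediated desilylation with buffered HF·pyridine frees O25–H under conditions that the carbamate, the lactone and the polyenes should tolerate.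

**Compound list**

1 | tert-butyl 2-[(4R,6S)-6-(hydroxymethyl)-2,2-dimethyl-1,3-dioxan-4-yl]acetate | CC(C)(C)OC(=O)C[C@H]1C[C@@H](CO)OC(C)(C)O1 | starting material
2 | tert-butyl 2-[(4R,6S)-6-formyl-2,2-dimethyl-1,3-dioxan-4-yl]acetate | CC(C)(C)OC(=O)C[C@H]1C[C@@H](C=O)OC(C)(C)O1 | intermediate
3 | tert-butyl 2-[(4R,6S)-6-ethynyl-2,2-dimethyl-1,3-dioxan-4-yl]acetate | CC(C)(C)OC(=O)C[C@H]1C[C@@H](C#C)OC(C)(C)O1 | intermediate
4 | (4R,6S)-6-ethynyl-4-hydroxyoxan-2-one | O=C1C[C@H](O)C[C@@H](C#C)O1 | intermediate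
5 | (4R,6S)-6-ethynyl-4-methoxyoxan-2-one | O=C1C[C@H](OC)C[C@@H](C#C)O1 | intermediate
6 | (4R,6S)-6-ethynyl-4-methoxyoxan-2-ol (both anomers) | OC1C[C@H](OC)C[C@@H](C#C)O1 | intermediate
7 | (3S,5S,7Z)-8-iodo-5-methoxynon-7-en-1-yn-3-ol | C#C[C@@H](O)C[C@@H](OC)C/C=C(\I)C | intermediate
8 | triethyl{[(3S,5S,7Z)-8-iodo-5-methoxynon-7-en-1-yn-3-yl]oxy}silane | C#C[C@@H](O[Si](CC)(CC)CC)C[C@@H](OC)C/C=C(\I)C | intermediate
9 | 2-[(1E,3S,5S,7Z)-8-iodo-5-methoxy-3-(triethylsilyloxy)nona-1,7-dien-1-yl]-4,4,5,5-tetramethyl-1,3,2-dioxaborolane | CC1(C)OB(/C=C/[C@@H](O[Si](CC)(CC)CC)C[C@@H](OC)C/C=C(\I)C)OC1(C)C | intermediate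
10 | but-2-yn-1-ol | CC#CCO | starting material
11 | sodium cyclic vinylalanate from 10 and Red-Al | CC1=CCO[Al-]1(OCCOC)OCCOC.[Na+] | intermediate
12 | (Z)-3-iodobut-2-en-1-ol | OC/C=C(\I)C | intermediate
13 | (Z)-3-iodobut-2-enal | O=C/C=C(\I)C | intermediate
14 | ethyl (2E,4Z)-5-iodohexa-2,4-dienoate | CCOC(=O)/C=C/C=C(\I)C | intermediate
15 | (E)-1,2-bis(tributylstannyl)ethene | CCCC[Sn](CCCC)(CCCC)/C=C/[Sn](CCCC)(CCCC)CCCC | starting material
16 | ethyl (2E,4Z,6E)-5-methyl-7-(tributylstannyl)hepta-2,4,6-trienoate | CCOC(=O)/C=C/C=C(C)\C=C\[Sn](CCCC)(CCCC)CCCC | intermediate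
17 | (2E,4Z,6E)-5-methyl-7-(tributylstannyl)hepta-2,4,6-trienoic acid | OC(=O)/C=C/C=C(C)\C=C\[Sn](CCCC)(CCCC)CCCC | intermediate
18 | C1–C15 tetraenoic acid with C15 pinacolboronate and C13-OTES | OC(=O)/C=C/C=C(C)\C=C\C(C)=C/C[C@H](OC)C[C@H](O[Si](CC)(CC)CC)/C=C/B1OC(C)(C)C(C)(C)O1 | intermediate
19 | (E)-3-zirconated but-2-enyl zirconocene alkoxide | Cl[Zr](C1C=CC=C1)(C1C=CC=C1)OC/C=C(C)/[Zr](Cl)(C1C=CC=C1)C1C=CC=C1 | intermediate
20 | (E)-3-iodobut-2-en-1-ol | OC/C=C(C)/I | intermediate
21 | (E)-3-iodobut-2-enal | O=C/C=C(C)/I | intermediate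
22 | tert-butyl N-[(2R)-1-oxopropan-2-yl]carbamate | C[C@@H](NC(=O)OC(C)(C)C)C=O | starting material
23 | diisopinocampheylborinate of 24 | C=C[C@H](C)[C@H](OB([C@@H]1C[C@@H]2C[C@H]([C@H]1C)C2(C)C)[C@@H]1C[C@@H]2C[C@H]([C@H]1C)C2(C)C)[C@@H](C)NC(=O)OC(C)(C)C | intermediate
24 | tert-butyl N-[(2R,3S,4S)-3-hydroxy-4-methylhex-5-en-2-yl]carbamate | C=C[C@H](C)[C@H](O)[C@@H](C)NC(=O)OC(C)(C)C | intermediate
25 | (2R,3S,4S)-3-hydroxy-4-methylhex-5-en-2-aminium chloride | C=C[C@H](C)[C@H](O)[C@@H](C)[NH3+].[Cl-] | intermediate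
26 | N-[(2R,3S,4S)-3-hydroxy-4-methylhex-5-en-2-yl]acetamide | C=C[C@H](C)[C@H](O)[C@@H](C)NC(C)=O | intermediate
27 | N-[(2R,3S,4S)-3-(tert-butyldimethylsilyloxy)-4-methylhex-5-en-2-yl]acetamide | C=C[C@H](C)[C@H](O[Si](C)(C)C(C)(C)C)[C@@H](C)NC(C)=O | intermediate
28 | secondary ozonide (1,2,4-trioxolane) of 27 | C1OOC(O1)[C@H](C)[C@H](O[Si](C)(C)C(C)(C)C)[C@@H](C)NC(C)=O | intermediate
29 | N-[(2R,3S,4R)-3-(tert-butyldimethylsilyloxy)-4-methyl-5-oxopentan-2-yl]acetamide | O=C[C@H](C)[C@H](O[Si](C)(C)C(C)(C)C)[C@@H](C)NC(C)=O | intermediate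
30 | (S)-but-3-yn-2-ol | C#C[C@H](C)O | starting material
31 | (S)-but-3-yn-2-yl methanesulfonate | C#C[C@H](C)OS(C)(=O)=O | intermediate
32 | N-[(2R,3S,4S,5R,6R)-3-(tert-butyldimethylsilyloxy)-5-hydroxy-4,6-dimethyloct-7-yn-2-yl]acetamide | C#C[C@@H](C)[C@H]([C@H](C)[C@H](O[Si](C)(C)C(C)(C)C)[C@@H](C)NC(C)=O)O | intermediate
33 | C20 (E)-alkenylstannane of the C20–C27 unit | CCCC[Sn](CCCC)(CCCC)/C=C/[C@@H](C)[C@H]([C@H](C)[C@H](O[Si](C)(C)C(C)(C)C)[C@@H](C)NC(C)=O)O | intermediate
34 | C17–C27 (18E,20E)-dienal | O=C/C=C(C)/C=C/[C@@H](C)[C@H]([C@H](C)[C@H](O[Si](C)(C)C(C)(C)C)[C@@H](C)NC(C)=O)O | intermediate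
35 | C16–C27 (16E,18E,20E)-trienyl iodide with free O23–H | I/C=C/C=C(C)/C=C/[C@@H](C)[C@H]([C@H](C)[C@H](O[Si](C)(C)C(C)(C)C)[C@@H](C)NC(C)=O)O | intermediate
36 | mixed anhydride of 18 and 2,4,6-trichlorobenzoic acid | O=C(OC(=O)/C=C/C=C(C)\C=C\C(C)=C/C[C@H](OC)C[C@H](O[Si](CC)(CC)CC)/C=C/B1OC(C)(C)C(C)(C)O1)c1c(Cl)cc(Cl)cc1Cl | intermediate
37 | open-chain ester (C15 boronate; C16 iodide) | I/C=C/C=C(C)/C=C/[C@@H](C)[C@H]([C@H](C)[C@H](O[Si](C)(C)C(C)(C)C)[C@@H](C)NC(C)=O)OC(=O)/C=C/C=C(C)\C=C\C(C)=C/C[C@H](OC)C[C@H](O[Si](CC)(CC)CC)/C=C/B1OC(C)(C)C(C)(C)O1 | intermediate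
38 | 24-membered macrolactone octaene | CO[C@@H]1C[C@H](O[Si](CC)(CC)CC)/C=C/C=C/C=C(C)/C=C/[C@@H](C)[C@H]([C@H](C)[C@H](O[Si](C)(C)C(C)(C)C)[C@@H](C)NC(C)=O)OC(=O)/C=C/C=C(C)\C=C\C(C)=C/C1 | intermediate
39 | 13-O-TES-25-O-TBS-13-O-descarbamoyl superstolide A | CO[C@@H]1C[C@H](O[Si](CC)(CC)CC)[C@@H]2C=C[C@@H]3/C=C(C)/C=C/[C@@H](C)[C@H]([C@H](C)[C@H](O[Si](C)(C)C(C)(C)C)[C@@H](C)NC(C)=O)OC(=O)/C=C/C=C(C)\C=C\[C@]3(C)[C@@H]2C1 | intermediate
40 | 25-O-TBS-13-O-descarbamoyl superstolide A | CO[C@@H]1C[C@H](O)[C@@H]2C=C[C@@H]3/C=C(C)/C=C/[C@@H](C)[C@H]([C@H](C)[C@H](O[Si](C)(C)C(C)(C)C)[C@@H](C)NC(C)=O)OC(=O)/C=C/C=C(C)\C=C\[C@]3(C)[C@@H]2C1 | intermediate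
41 | N-trichloroacetyl carbamate of 40 | CO[C@@H]1C[C@H](OC(=O)NC(=O)C(Cl)(Cl)Cl)[C@@H]2C=C[C@@H]3/C=C(C)/C=C/[C@@H](C)[C@H]([C@H](C)[C@H](O[Si](C)(C)C(C)(C)C)[C@@H](C)NC(C)=O)OC(=O)/C=C/C=C(C)\C=C\[C@]3(C)[C@@H]2C1 | intermediate
42 | 25-O-TBS superstolide A | CO[C@@H]1C[C@H](OC(N)=O)[C@@H]2C=C[C@@H]3/C=C(C)/C=C/[C@@H](C)[C@H]([C@H](C)[C@H](O[Si](C)(C)C(C)(C)C)[C@@H](C)NC(C)=O)OC(=O)/C=C/C=C(C)\C=C\[C@]3(C)[C@@H]2C1 | intermediate
43 | superstolide A | CO[C@@H]1C[C@H](OC(N)=O)[C@@H]2C=C[C@@H]3/C=C(C)/C=C/[C@@H](C)[C@H]([C@H](C)[C@H](O)[C@@H](C)NC(C)=O)OC(=O)/C=C/C=C(C)\C=C\[C@]3(C)[C@@H]2C1 | target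

**Step count.** Total steps: 30. Longest linear sequence: 15 steps (steps 1–8, 13, 25–30, from compound 1). The branch from 22 counts 14 steps.

**Steps most likely to fail**

**Step 27 (transannular Diels–Alder reaction).**
- What may go wrong: the cycloaddition may be too slow, so that 6π-electrocyclisation of the 2E,4Z,6E-triene, E/Z isomerisation or polymerisation take over. Alternatively, the conformational demands of the C22–C23 region may erode the facial bias from C11/C13.
- Fallback: run the cycloaddition before ring closure. It sets out from 18 and 35.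
- Intermolecular Suzuki–Miyaura coupling (Pd(PPh3)4, TlOEt, aqueous THF, rt) would join C15 to C16 and give the open-chain octaene hydroxy acid F1.
- Heating in toluene with BHT would trigger a type-1 intramolecular Diels–Alder reaction of the 1,7,9-decatriene unit. This is governed only by the chair tether and the endo preference of the Z-dienophile, and would give the cis-decalin hydroxy acid F2.
- Yamaguchi macrolactonisation on O23 at high dilution would then close the 16-membered ring and come back to the route at 39.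

**Step 26 (Suzuki–Miyaura macrocyclisation).**
- What may go wrong: oligomerisation, protodeboronation of the allylically oxygenated alkenylboronate, or decay of the trienyl iodide before transmetalation.
- Fallback: close the same bond by a Heck reaction that needs no metal on C15. It sets out from 8.
- Hydrozirconation with Cp2ZrHCl followed by protonolysis with water would give the terminal alkene (3S,5S,7Z)-8-iodo-5-methoxy-3-(triethylsilyloxy)nona-1,7-diene F3.
- Stille coupling with 17, as in step 13, would give the C1–C15 tetraenoic acid with a vinyl terminus F4.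
- Yamaguchi esterification with 35 would give the iodide/vinyl ester F5.
- Intramolecular Heck coupling (Pd(OAc)2, Ag2CO3, DMF, high dilution) at the only monosubstituted alkene would form C15–C16 as the E-alkene and come back to the route at 38.

**Step 6 (iodo-olefination of the lactol).**
- What may go wrong: slow ring opening of the lactolate at the low temperature that the fragile iodo-ylide tolerates, proton transfer from O–H to the ylide, β-elimination of methoxide from the released aldehyde, and erosion of the Z selectivity.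
- Fallback: give up the lactol as aldehyde surrogate and open the ring first. It sets out from 5.
- Aminolysis with MeNH(OMe)·HCl and AlMe3 would give the Weinreb amide (3R,5S)-5-hydroxy-N,3-dimethoxy-N-methylhept-6-ynamide F6.
- Silylation with TESCl and imidazole would give its TES ether F7.
- DIBAL-H at −78 °C would give the free aldehyde (3R,5S)-3-methoxy-5-(triethylsilyloxy)hept-6-ynal F8, which carries no hydroxyl proton.
- Olefination of this aldehyde with the α-iodoethylidene ylide would come back to the route at 8.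

**Further compounds**

F1 | step 27 | open-chain C1–C27 octaene hydroxy acid | OC(=O)/C=C/C=C(C)\C=C\C(C)=C/C[C@H](OC)C[C@H](O[Si](CC)(CC)CC)/C=C/C=C/C=C(C)/C=C/[C@@H](C)[C@H]([C@H](C)[C@H](O[Si](C)(C)C(C)(C)C)[C@@H](C)NC(C)=O)O
F2 | step 27 | cis-decalin hydroxy acid (seco acid of 39) | CO[C@@H]1C[C@H](O[Si](CC)(CC)CC)[C@@H]2C=C[C@H](/C=C(C)/C=C/[C@@H](C)[C@H]([C@H](C)[C@H](O[Si](C)(C)C(C)(C)C)[C@@H](C)NC(C)=O)O)[C@](C)(/C=C/C(C)=C\C=C\C(O)=O)[C@@H]2C1
F3 | step 26 | (3S,5S,7Z)-8-iodo-5-methoxy-3-(triethylsilyloxy)nona-1,7-diene | C=C[C@@H](O[Si](CC)(CC)CC)C[C@@H](OC)C/C=C(\I)C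
F4 | step 26 | C1–C15 tetraenoic acid with a vinyl terminus | OC(=O)/C=C/C=C(C)\C=C\C(C)=C/C[C@H](OC)C[C@H](O[Si](CC)(CC)CC)C=C
F5 | step 26 | iodide/vinyl ester | I/C=C/C=C(C)/C=C/[C@@H](C)[C@H]([C@H](C)[C@H](O[Si](C)(C)C(C)(C)C)[C@@H](C)NC(C)=O)OC(=O)/C=C/C=C(C)\C=C\C(C)=C/C[C@H](OC)C[C@H](O[Si](CC)(CC)CC)C=C
F6 | step 6 | (3R,5S)-5-hydroxy-N,3-dimethoxy-N-methylhept-6-ynamide | CON(C)C(=O)C[C@H](OC)C[C@H](O)C#C
F7 | step 6 | (3R,5S)-N,3-dimethoxy-N-methyl-5-(triethylsilyloxy)hept-6-ynamide | CON(C)C(=O)C[C@H](OC)C[C@H](O[Si](CC)(CC)CC)C#C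
F8 | step 6 | (3R,5S)-3-methoxy-5-(triethylsilyloxy)hept-6-ynal | O=CC[C@H](OC)C[C@H](O[Si](CC)(CC)CC)C#C
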